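**Retrosynthetic overview**
1. Numbering used throughout: the ten-membered ring is C1 (ketone), C2, C3, C4 (carbinol), C5=C6, C7, C8 (senecioate), C9, C10 (methyl). The butenolide ring is O–C6–C7=C11–C12(=O), and C13 is the CH2OAc carbon on C11.
2. Enabling feature: C6 belongs to both rings and is an enol-ester carbon. Its lactone O lies cis to C4 across C5=C6, and the C7=C11 bond holds C12 cis to C6. This is the anti-addition product of a (Z)-2-en-4-ynoic acid (C12–C11=C7–C6≡C5) onto its own alkyne, which sits between a tertiary propargylic carbinol (C4) and an sp2 carbon (C7).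
3. Key disconnection: O–C6 (5-exo-dig lactonization) and C6–C7 (sp–sp2 coupling) are cut together. Both rings vanish, leaving acyclic seco acid 24 with a terminal alkyne at one end and a (Z)-β-triflyloxyacrylic acid at the other. In the forward sense the ten-membered ring closes first and the butenolide second, in one flask.
4. 24 comes from a C7–C11 aldol, oxidation and chelate-controlled enol triflation, which fixes C7=C11. The C1–C2 bond comes from union of an organolithium (C2–C6, C4 set by Sharpless epoxidation) with a trans-α-methyl-γ-lactone (C1, C7–C10; C8 from the chiral pool, C10 by enolate methylation).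
5. A temporary tetrahydrofuran ring (methyl ketal of C1 with O8) masks ketone and carbinol during the enolate steps. It is opened again before O8 is acylated.

Key step: step 18

Assumption: 27 is taken as the open 4-hydroxy-1-ketone as drawn. Reversible closure of O4 onto C1 (ring–chain tautomerism of a γ-hydroxy ketone) is not treated as a separate compound.

**Step 1**
Reactants: 1 (E)-3-methylpent-2-en-4-yn-1-ol
Product: 2 [(2S,3S)-3-ethynyl-3-methyloxiran-2-yl]methanol
Conditions: Ti(OiPr)4 (10 mol %), L-(+)-diethyl tartrate (12 mol %), t-BuOOH, 4 Å MS, CH2Cl2, −20 °C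
Reagents that add atoms: tert-butyl hydroperoxide CC(C)(C)OO
Why: Sharpless asymmetric epoxidation, in which the complex formed from Ti(OiPr)4 and L-(+)-diethyl tartrate delivers oxygen to one face of the E-allylic alcohol and so sets the future C4 (the second epoxide centre is erased in step 2), while the alkyne is not attacked.

**Step 2**
Reactants: 2 [(2S,3S)-3-ethynyl-3-methyloxiran-2-yl]methanol
Product: 3 (3R)-3-methylpent-4-yne-1,3-diol
Conditions: NaAlH2(OCH2CH2OMe)2, THF, −20 → 0 °C; aq. potassium sodium tartrate
Reagents that add atoms: none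
Why: Hydroxyl-directed reductive opening of a 2,3-epoxy alcohol, in which the alkoxyaluminate delivers hydride intramolecularly to the secondary epoxide carbon so that the C4–O bond and its configuration are kept, while the terminal alkyne is shielded as its aluminium acetylide at low temperature.

**Step 3**
Reactants: 3 (3R)-3-methylpent-4-yne-1,3-diol
Product: 4 (3R)-5-iodo-3-methylpent-1-yn-3-ol
Conditions: I2, PPh3, imidazole, CH2Cl2, 0 °C
Reagents that add atoms: iodine II
Why: Appel-type iodination is selective for the primary alcohol because the tertiary propargylic alcohol cannot undergo displacement of an oxyphosphonium group.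

**Step 4**
Reactants: 4 (3R)-5-iodo-3-methylpent-1-yn-3-ol
Product: 5 (3R)-5-iodo-3-(methoxymethoxy)-3-methylpent-1-yne
Conditions: MeOCH2Cl, iPr2NEt, CH2Cl2, 0 °C → rt
Reagents that add atoms: chloromethyl methyl ether COCCl
Why: Acetal (MOM) protection of the tertiary alcohol gives a group with no acidic proton and no migrating silyl group, which survives organolithium, fluoride and mild acid and falls with strong acid in step 17.

**Step 5**
Reactants: 6 (5R)-5-(hydroxymethyl)dihydrofuran-2(3H)-one
Product: 7 (5R)-5-{[(tert-butyldiphenylsilyl)oxy]methyl}dihydrofuran-2(3H)-one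
Conditions: t-BuPh2SiCl, imidazole, DMF, rt
Reagents that add atoms: tert-butyl(chloro)diphenylsilane CC(C)(C)[Si](Cl)(c1ccccc1)c1ccccc1
Why: Standard silylation of a primary alcohol installs the bulky group that shields one lactone face in step 6.

**Step 6**
Reactants: 7 (5R)-5-{[(tert-butyldiphenylsilyl)oxy]methyl}dihydrofuran-2(3H)-one
Product: 9 (3S,5R)-5-{[(tert-butyldiphenylsilyl)oxy]methyl}-3-methyldihydrofuran-2(3H)-one (trans), via lithium enolate 8 (not isolated)
Conditions: LiN(iPr)2, THF, −78 °C; MeI, −78 °C
Reagents that add atoms: iodomethane CI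
Why: Substrate-controlled lactone enolate alkylation, in which MeI approaches enolate 8 anti to the silyloxymethyl group on C8 and so sets C10 trans to it.

**Step 7**
Reactants: 5 (3R)-5-iodo-3-(methoxymethoxy)-3-methylpent-1-yne; 9 (3S,5R)-5-{[(tert-butyldiphenylsilyl)oxy]methyl}-3-methyldihydrofuran-2(3H)-one
Product: 11 (2R,4S,8R)-1-[(tert-butyldiphenylsilyl)oxy]-2-hydroxy-8-(methoxymethoxy)-4,8-dimethyldec-9-yn-5-one (open form of its hemiketal), via dilithio reagent 10 (not isolated)
Conditions: 5 added to t-BuLi (3.2 equiv), Et2O–pentane, −78 °C; then 9, THF, −78 °C; H2O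
Reagents that add atoms: none
Why: Iodine–lithium exchange followed by single acyl addition to a γ-lactone, in which inverse addition to excess t-BuLi converts both C–I and C≡C–H, the alkyllithium end of 10 is far more nucleophilic than the acetylide end, and the lactolate persists at −78 °C so that neither a second addition nor epimerization at C10 takes place.

**Step 8**
Reactants: 11 hydroxy ketone (2R,4S,8R)
Product: 12 (2R,4S)-2-{[(tert-butyldiphenylsilyl)oxy]methyl}-5-methoxy-5-[(3R)-3-(methoxymethoxy)-3-methylpent-4-yn-1-yl]-4-methyltetrahydrofuran (both epimers at the ketal carbon C1)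
Conditions: pyridinium p-toluenesulfonate (cat.), MeOH, rt
Reagents that add atoms: methanol CO
Why: Acid-catalysed mixed ketal formation from the γ-hydroxy ketone closes the temporary tetrahydrofuran ring, which masks the C1 ketone and O8 and blocks enolization at C10, while O7 stays silylated so that no six-membered ketal can form.

**Step 9**
Reactants: 12 silyl ether ketal
Product: 13 {(2R,4S)-5-methoxy-5-[(3R)-3-(methoxymethoxy)-3-methylpent-4-yn-1-yl]-4-methyltetrahydrofuran-2-yl}methanol
Conditions: Bu4NF, THF, 0 °C → rt
Reagents that add atoms: none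
Why: Fluoride desilylation under basic conditions frees O7 without equilibrating the ketal or touching the MOM ether.

**Step 10**
Reactants: 13 ketal alcohol
Product: 14 (2R,4S)-5-methoxy-5-[(3R)-3-(methoxymethoxy)-3-methylpent-4-yn-1-yl]-4-methyltetrahydrofuran-2-carbaldehyde
Conditions: Dess–Martin periodinane, pyridine, CH2Cl2, 0 °C → rt
Reagents that add atoms: none
Why: Dess–Martin oxidation buffered with pyridine gives the α-alkoxy aldehyde (C7) without epimerization at C8 or loss of the ketal.

**Step 11**
Reactants: 15 tert-butyl 3-hydroxypropanoate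
Product: 16 tert-butyl 3-[(tert-butyldimethylsilyl)oxy]propanoate
Conditions: t-BuMe2SiCl, imidazole, DMF, rt
Reagents that add atoms: tert-butyl(chloro)dimethylsilane CC(C)(C)[Si](C)(C)Cl
Why: Standard silylation provides the C11–C13 building block with C13 already oxygenated.

**Step 12**
Reactants: 16 tert-butyl 3-[(tert-butyldimethylsilyl)oxy]propanoate; 14 ketal aldehyde
Product: 18 tert-butyl 2-{[(tert-butyldimethylsilyl)oxy]methyl}-3-hydroxy-3-(ketal tetrahydrofuran-2-yl)propanoate (diastereomers at C7 and C11), via ester enolate 17 (not isolated)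
Conditions: 16, LiN(iPr)2, THF, −78 °C; then 14, −78 °C; H2O
Reagents that add atoms: none
Why: Lithium ester enolate aldol addition forms C7–C11 at a temperature where β-elimination of the silyloxy group is slow and no other carbonyl group is exposed, and both new centres are erased in steps 13 and 14.

**Step 13**
Reactants: 18 aldol adduct
Product: 19 tert-butyl 2-{[(tert-butyldimethylsilyl)oxy]methyl}-3-oxo-3-(ketal tetrahydrofuran-2-yl)propanoate
Conditions: Dess–Martin periodinane, pyridine, CH2Cl2, rt
Reagents that add atoms: none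
Why: Dess–Martin oxidation of a β-hydroxy ester gives the β-keto ester under neutral conditions that avoid retro-aldol cleavage.

**Step 14**
Reactants: 19 β-keto ester
Product: 21 tert-butyl (Z)-2-{[(tert-butyldimethylsilyl)oxy]methyl}-3-(ketal tetrahydrofuran-2-yl)-3-{[(trifluoromethyl)sulfonyl]oxy}prop-2-enoate, via chelated lithium enolate 20 (not isolated)
Conditions: LiN(SiMe3)2 (1.05 equiv), THF, −78 °C; N-(5-chloro-2-pyridyl)bis(trifluoromethanesulfonimide), −78 → 0 °C
Reagents that add atoms: N-(5-chloropyridin-2-yl)bis(trifluoromethanesulfonimide) O=S(=O)(C(F)(F)F)N(c1ccc(Cl)cn1)S(=O)(=O)C(F)(F)F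
Why: O-sulfonylation of a chelated β-keto ester enolate, in which lithium bridges the enolate oxygen and the ester carbonyl in 20 so that the triflate is fixed cis to CO2tBu and C8 cis to C13, as known for 2-substituted 3-oxo esters.

**Step 15**
Reactants: 21 enol triflate ketal
Product: 22 tert-butyl (2Z,4R,6S,10R)-2-{[(tert-butyldimethylsilyl)oxy]methyl}-4-hydroxy-10-(methoxymethoxy)-6,10-dimethyl-7-oxo-3-{[(trifluoromethyl)sulfonyl]oxy}dodec-2-en-11-ynoate (open form of its hemiketal)
Conditions: pyridinium p-toluenesulfonate, acetone–H2O (10:1), rt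
Reagents that add atoms: water O
Why: Mild hydrolysis removes the temporary ring because a 2-methoxytetrahydrofuran ketal ionizes far faster than the MOM ether, the primary silyl ether or the tert-butyl ester, and O4 is still protected so that no spiroketal can form.

**Step 16**
Reactants: 22 hydroxy ketone triflate
Product: 23 tert-butyl (2Z,4R,6S,10R)-2-{[(tert-butyldimethylsilyl)oxy]methyl}-10-(methoxymethoxy)-6,10-dimethyl-4-[(3-methylbut-2-enoyl)oxy]-7-oxo-3-{[(trifluoromethyl)sulfonyl]oxy}dodec-2-en-11-ynoate
Conditions: 3-methylbut-2-enoyl chloride, pyridine, DMAP (cat.), CH2Cl2, 0 °C → rt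
Reagents that add atoms: 3-methylbut-2-enoyl chloride CC(C)=CC(=O)Cl
Why: Acylation of the only free secondary alcohol drains the hemiketal equilibrium into the open keto ester, and pyridine rather than a trialkylamine avoids the vinylketene path that would deconjugate the senecioyl group.

**Step 17**
Reactants: 23 fully protected seco ester
Product: 24 (2Z,4R,6S,10R)-10-hydroxy-2-(hydroxymethyl)-6,10-dimethyl-4-[(3-methylbut-2-enoyl)oxy]-7-oxo-3-{[(trifluoromethyl)sulfonyl]oxy}dodec-2-en-11-ynoic acid
Conditions: CF3CO2H–CH2Cl2–H2O (9:9:1), 0 °C → rt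
Reagents that add atoms: none
Why: One acidolysis removes the tert-butyl ester, the primary silyl ether and the MOM acetal, while the vinyl triflate, the senecioate, the ketone and the alkyne are acid-stable and the alkynyl group disfavours ionization at C4.

**Step 18**
Reactants: 24 seco acid
Product: 26 13-O-deacetyl target (bicyclic hydroxymethyl butenolide), via cyclodecenyne acid 25 (not isolated)
Conditions: Pd(PPh3)4 (10 mol %), CuI (20 mol %), Et3N (5 equiv), MeCN–THF, 24 added by syringe pump over 12 h (final 1 mM), 40 °C, argon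
Reagents that add atoms: none
Why: Proposed new method: zerovalent palladium inserts into the C7–OTf bond of 24 with retention, the alkynylcopper species formed at C6 from CuI and Et3N transmetalates intramolecularly, and reductive elimination from the eleven-membered palladacycle forges C6–C7 to give cyclodecenyne acid 25, whose carboxylate then adds to C6 of the metal-coordinated C5≡C6 bond and is released by protodemetalation as 26. The closest known reaction type is the intermolecular one-pot Sonogashira coupling/lactonization of (Z)-3-halo- or 3-sulfonyloxyacrylic acids with terminal alkynes to (Z)-γ-alkylidenebutenolides under the same Pd(PPh3)4/CuI/amine system, and what is new is that the coupling stage closes a ten-membered ring. Modes of closure: the ten-membered carbocycle closes by sp–sp2 cross-coupling with the alkyne endocyclic, and the butenolide closes by 5-exo-dig attack of O on C6, which is easy because the C7=C11 bond holds the carboxylate in the plane of the in-plane π orbital of the alkyne. No stereocentre is formed; the only new stereoelement, the C5=C6 geometry (lactone O cis to C4, a trans alkene within the ten-membered ring), follows from anti addition of O and H across the alkyne, and C4, C8 and C10 are untouched because the only base is Et3N. The step needs ring closure to beat oligomerization, which is served by syringe-pump dilution, by the quaternary C4 and the trigonal ring atoms C1 and C7 that thin out transannular contacts, by the modest strain of a cyclodecyne, and by the irreversible drain of 25 into the less strained 26. It also needs 5-exo to beat 6-endo attack, which is secured because C5 is shielded by the quaternary C4 and because a pyranone would have to be bridged across its 1,3-positions by only seven atoms.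

**Step 19**
Reactants: 26 13-O-deacetyl target
Product: 27 target CNP0186726.1
Conditions: Ac2O, pyridine, CH2Cl2, 0 °C
Reagents that add atoms: acetic anhydride CC(=O)OC(C)=O
Why: Acetylation without a nucleophilic catalyst is selective for the primary allylic alcohol at C13 over the tertiary alcohol at C4.

**Compound list**
1 | (E)-3-methylpent-2-en-4-yn-1-ol | C#C/C(C)=C/CO | starting material
2 | [(2S,3S)-3-ethynyl-3-methyloxiran-2-yl]methanol | OC[C@@H]1O[C@@]1(C)C#C | intermediate
3 | (3R)-3-methylpent-4-yne-1,3-diol | C#C[C@](C)(O)CCO | intermediate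
4 | (3R)-5-iodo-3-methylpent-1-yn-3-ol | C#C[C@](C)(O)CCI | intermediate
5 | (3R)-5-iodo-3-(methoxymethoxy)-3-methylpent-1-yne | C#C[C@](C)(OCOC)CCI | intermediate
6 | (5R)-5-(hydroxymethyl)dihydrofuran-2(3H)-one | O=C1CC[C@H](CO)O1 | starting material
7 | (5R)-5-{[(tert-butyldiphenylsilyl)oxy]methyl}dihydrofuran-2(3H)-one | O=C1CC[C@H](CO[Si](c2ccccc2)(c2ccccc2)C(C)(C)C)O1 | intermediate
8 | lithium enolate of 7 | [Li]OC1=CC[C@H](CO[Si](c2ccccc2)(c2ccccc2)C(C)(C)C)O1 | intermediate
9 | (3S,5R)-5-{[(tert-butyldiphenylsilyl)oxy]methyl}-3-methyldihydrofuran-2(3H)-one | O=C1[C@@H](C)C[C@H](CO[Si](c2ccccc2)(c2ccccc2)C(C)(C)C)O1 | intermediate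
10 | dilithio reagent from 5 (alkyllithium at C2, lithium acetylide at C6) | [Li]C#C[C@](C)(OCOC)CC[Li] | intermediate
11 | (2R,4S,8R)-1-[(tert-butyldiphenylsilyl)oxy]-2-hydroxy-8-(methoxymethoxy)-4,8-dimethyldec-9-yn-5-one | C#C[C@](C)(OCOC)CCC(=O)[C@@H](C)C[C@@H](O)CO[Si](c1ccccc1)(c1ccccc1)C(C)(C)C | intermediate
12 | methyl ketal of 11 (2-methoxytetrahydrofuran from C1 and O8, both C1 epimers) | C#C[C@](C)(OCOC)CCC1(OC)O[C@@H](CO[Si](c2ccccc2)(c2ccccc2)C(C)(C)C)C[C@@H]1C | intermediate
13 | ketal alcohol (free C7–OH) | C#C[C@](C)(OCOC)CCC1(OC)O[C@@H](CO)C[C@@H]1C | intermediate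
14 | ketal aldehyde (C7 = CHO) | C#C[C@](C)(OCOC)CCC1(OC)O[C@@H](C=O)C[C@@H]1C | intermediate
15 | tert-butyl 3-hydroxypropanoate | CC(C)(C)OC(=O)CCO | starting material
16 | tert-butyl 3-[(tert-butyldimethylsilyl)oxy]propanoate | CC(C)(C)OC(=O)CCO[Si](C)(C)C(C)(C)C | intermediate
17 | lithium enolate of 16 | [Li]OC(OC(C)(C)C)=CCO[Si](C)(C)C(C)(C)C | intermediate
18 | aldol adduct (C7 carbinol, diastereomers at C7 and C11) | C#C[C@](C)(OCOC)CCC1(OC)O[C@@H](C(O)C(CO[Si](C)(C)C(C)(C)C)C(=O)OC(C)(C)C)C[C@@H]1C | intermediate
19 | β-keto ester (C7 ketone) | C#C[C@](C)(OCOC)CCC1(OC)O[C@@H](C(=O)C(CO[Si](C)(C)C(C)(C)C)C(=O)OC(C)(C)C)C[C@@H]1C | intermediate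
20 | chelated lithium enolate of 19 (OLi cis to CO2tBu) | C#C[C@](C)(OCOC)CCC1(OC)O[C@@H](/C(O[Li])=C(\CO[Si](C)(C)C(C)(C)C)C(=O)OC(C)(C)C)C[C@@H]1C | intermediate
21 | (Z)-enol triflate ketal | C#C[C@](C)(OCOC)CCC1(OC)O[C@@H](/C(OS(=O)(=O)C(F)(F)F)=C(\CO[Si](C)(C)C(C)(C)C)C(=O)OC(C)(C)C)C[C@@H]1C | intermediate
22 | hydroxy ketone enol triflate (2Z,4R,6S,10R) | C#C[C@](C)(OCOC)CCC(=O)[C@@H](C)C[C@@H](O)/C(OS(=O)(=O)C(F)(F)F)=C(\CO[Si](C)(C)C(C)(C)C)C(=O)OC(C)(C)C | intermediate
23 | senecioate of 22 | C#C[C@](C)(OCOC)CCC(=O)[C@@H](C)C[C@@H](OC(=O)C=C(C)C)/C(OS(=O)(=O)C(F)(F)F)=C(\CO[Si](C)(C)C(C)(C)C)C(=O)OC(C)(C)C | intermediate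
24 | seco acid (2Z,4R,6S,10R) | C#C[C@](C)(O)CCC(=O)[C@@H](C)C[C@@H](OC(=O)C=C(C)C)/C(OS(=O)(=O)C(F)(F)F)=C(\CO)C(=O)O | intermediate
25 | cyclodecenyne acid (ten-membered C5≡C6 ring, exocyclic C7=C11, CO2H cis to C6) | O=C(O)/C(CO)=C1\C#C[C@](C)(O)CCC(=O)[C@@H](C)C[C@H]1OC(=O)C=C(C)C | intermediate
26 | 13-O-deacetyl target | OCC1=C2/C(=C/[C@](C)(O)CCC(=O)[C@@H](C)C[C@H]2OC(=O)C=C(C)C)OC1=O | intermediate
27 | CNP0186726.1 | CC(=O)OCC1=C2/C(=C/[C@](C)(O)CCC(=O)[C@@H](C)C[C@H]2OC(=O)C=C(C)C)OC1=O | target

**Step count**
Total step count: 19. Longest linear sequence: 16 (steps 1–4, 7–10, 12–19).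

**Steps most likely to fail**

Step 18. Intermolecular coupling and oxidative alkyne dimerization may outrun the slow ring-closing transmetalation. The vinylpalladium intermediate may also be diverted by carbopalladation of the senecioate double bond. The fallback separates the two ring closures and moves the carbocycle closure to the protected ester stage.
- It sets out from 23 and comes back at 26.
- 23 is stannylated at the terminal alkyne with Bu3SnOMe (toluene, 60 °C, methanol removed) to give the alkynylstannane F1.
- An intramolecular Stille coupling (Pd2(dba)3, AsPh3, LiCl, THF–NMP, syringe pump) closes the ring to the protected cyclodecenyne tert-butyl ester F2, which can be purified.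
- Acidolysis as in step 17 gives 25 as an isolated compound.
- AgNO3 (10 mol %) in acetone then effects the known 5-exo-dig lactonization of the enynoic acid to 26.

Step 2. Hydride may attack in the SN2' sense at the alkyne terminus, or hydroalumination of the propargylic alkoxide may compete with the directed epoxide opening. The fallback replaces hydride delivery by electron transfer at the ester oxidation level.
- It sets out from 2 and comes back at 3.
- 2 is oxidized with TEMPO (cat.) and PhI(OAc)2 in MeCN–H2O to the epoxy acid F3.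
- Esterification with Me3SiCHN2 gives the methyl glycidate F4.
- SmI2 in THF–MeOH at −78 °C cleaves only the Cα–O bond and gives methyl (3R)-3-hydroxy-3-methylpent-4-ynoate F5 with the tertiary centre intact.
- LiBH4 (Et2O, 0 °C) reduces the ester to 3.

Step 7. Proton transfer from an alkyne C–H to the alkyllithium may occur before the lactone is added. Lactone enolization or a second addition are further failure processes. The fallback changes the metal and the acyl partner.
- It sets out from 9 and 5 and comes back at 12.
- 9 is opened with EtSH and AlMe3 (CH2Cl2, 0 °C) to the hydroxy thioester F6.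
- This is silylated at once (Et3SiCl, imidazole) to the triethylsilyl ether thioester F7.
- 5 is converted with Zn dust and LiCl (THF, rt) into the alkylzinc iodide F8, which is not basic enough to deprotonate the alkyne.
- A PdCl2(PPh3)2-catalysed Fukuyama ketone synthesis joins F7 and F8 to the silyl-protected ketone F9.
- Pyridinium p-toluenesulfonate in MeOH removes the triethylsilyl group and closes the ketal to 12.

**Further compounds**
F1 | step 18 | alkynylstannane of 23 | CCCC[Sn](CCCC)(CCCC)C#C[C@](C)(OCOC)CCC(=O)[C@@H](C)C[C@@H](OC(=O)C=C(C)C)/C(OS(=O)(=O)C(F)(F)F)=C(\CO[Si](C)(C)C(C)(C)C)C(=O)OC(C)(C)C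
F2 | step 18 | protected cyclodecenyne tert-butyl ester | CC(C)(C)OC(=O)/C(CO[Si](C)(C)C(C)(C)C)=C1\C#C[C@](C)(OCOC)CCC(=O)[C@@H](C)C[C@H]1OC(=O)C=C(C)C
F3 | step 2 | (2R,3S)-3-ethynyl-3-methyloxirane-2-carboxylic acid | OC(=O)[C@@H]1O[C@@]1(C)C#C
F4 | step 2 | methyl (2R,3S)-3-ethynyl-3-methyloxirane-2-carboxylate | COC(=O)[C@@H]1O[C@@]1(C)C#C
F5 | step 2 | methyl (3R)-3-hydroxy-3-methylpent-4-ynoate | C#C[C@](C)(O)CC(=O)OC
F6 | step 7 | S-ethyl (2S,4R)-5-[(tert-butyldiphenylsilyl)oxy]-4-hydroxy-2-methylpentanethioate | CCSC(=O)[C@@H](C)C[C@@H](O)CO[Si](c1ccccc1)(c1ccccc1)C(C)(C)C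
F7 | step 7 | triethylsilyl ether of F6 | CCSC(=O)[C@@H](C)C[C@@H](O[Si](CC)(CC)CC)CO[Si](c1ccccc1)(c1ccccc1)C(C)(C)C
F8 | step 7 | alkylzinc iodide from 5 | I[Zn]CC[C@@](C)(OCOC)C#C
F9 | step 7 | O8-triethylsilyl ether of 11 | C#C[C@](C)(OCOC)CCC(=O)[C@@H](C)C[C@@H](O[Si](CC)(CC)CC)CO[Si](c1ccccc1)(c1ccccc1)C(C)(C)C
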